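At the time of reading, 10 min, I wanted a ledger for each flask showing where every mole of substrate, the limiting reagent, had gone.

| flask | substrate | temperature | remark | time |
|---|---|---|---|---|
| gamma | 0.055 M | 48 °C | run made earlier |  |
| theta | 0.083 M | 64 °C | run made earlier |  |
| Sunday's | 0.11 M | 40 °C |  | 10 min |
| Wednesday's | 0.11 M | 70 °C |  | 10 min |

| run | time / min | target / % | side product / % |
|---|---|---|---|
| gamma | 1.33 | 1 | 2 |
| gamma | 3.00 | 0 | 5 |
| gamma | 4.00 | 0 | 9 |
| gamma | 6.00 | 1 | 13 |
| gamma | 8.00 | 0 | 14 |
| gamma | 10.0 | 0 | 18 |
| theta | 0.250 | 1 | 5 |
| theta | 0.417 | 1 | 7 |
| theta | 0.667 | 0 | 11 |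
| theta | 1.00 | 2 | 13 |
| theta | 1.33 | 0 | 13 |
| theta | 2.00 | 0 | 26 |
| theta | 3.00 | 2 | 33 |

(scatter of a reading: 2 percentage points)



1. the flask that comes out highest in share of target in all that became target or side product or over-reaction product, or "all alike" when all lie within 1.5 percentage points (Sunday's / Wednesday's / all alike)
2. share of target in all that became target or side product or over-reaction product, Sunday's
3. share of target in all that became target or side product or over-reaction product, Wednesday's

The first entry could be read: at their last readings gamma had put 18% of its charge into side product and theta 33%, while target never stood clear of the scatter. Substrate and over-reaction product were not read, so the rest of each book stayed open. I solved the early end first, taking k as side product per minute of charge, averaged up to the last reading: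

k(gamma) = 0.0180 min⁻¹, k(theta) = 0.110 min⁻¹

The late end is the charge itself, which cannot be booked twice. I joined the ends by drawing ln k straight against temperature through both runs and taking 1/k at each flask's temperature:

τ(Sunday's) = 137 min

τ(Wednesday's) = 4.61 min

This τ was what I carried: the charge clock, the time in which side product at its read rate would by itself take up the whole charge. Both runs had been read well inside their clocks. Sunday's, too, would be read inside its clock, so I booked it as mostly substrate, with target as faint as in the runs. Wednesday's would be read beyond its clock, where no run had looked, so I expected it to stand apart, though I could put no number on its share.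

The forecast said all alike, with Sunday's at 3% (0% to 9%) and Wednesday's at 4% (0% to 12%): “I expect both flasks to give only a few percent, so I call them alike, with wide ranges”. I parted from it on Wednesday's.

The highest share came from Wednesday's, with Sunday's at 0.0506% and Wednesday's at 22.8%.

    substrate → side product (k = 0.300 min⁻¹, Ea = 99.0 kJ mol⁻¹)
    substrate → intermediate A (k = 0.240 min⁻¹, Ea = 95.0 kJ mol⁻¹)
    intermediate A ⇌ intermediate B (K = 17.0, k = 0.110 min⁻¹, Ea = 101 kJ mol⁻¹, ΔH = −67.0 kJ mol⁻¹)
    intermediate B → target (k = 0.320 min⁻¹, Ea = 107 kJ mol⁻¹)
    target → over-reaction product (k = 0.0220 min⁻¹, Ea = 102 kJ mol⁻¹)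
    (constants at 70 °C)

Wednesday's, read past its clock of 4.61 min, held 0.45% substrate beside 16.8% target. The time allowed was the main reason for Wednesday's share: left until 100 min, the same flask gave 6.93% instead of 22.8%, with over-reaction product at 37.5%. The neighbour like Wednesday's but kept at 55 °C has a clock of 25.2 min, longer than its 10 min, and it ended with 32% substrate and a share of 1.82%.

The earlier runs and the new flask stem from a simulated flask on assumed constants; noise was put on by code.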